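I had no constants for this flask, so two earlier runs had to tell me whether 8.0 d at 3.00 equiv was worth charging, or whether the charge itself was the thing to change.

| setting | midnight | spring | flask |
|---|---|---|---|
| substrate | 0.067 M (in portions, 2) | 0.15 M (in portions, 2) | 0.10 M (in portions, 2) |
| reagent | 3 equiv | 3 equiv | 3.00 equiv |
| remark | run made earlier; portions every 50 min | run made earlier; portions every 50 min | the portions of substrate follow each other after 50 min, the first at the start |
| time |  |  | 8.0 d |

| run | time / d | single product / % | isomer of the product / % |
|---|---|---|---|
| midnight | 2.50 | 16.0 | 46.3 |
| midnight | 5.00 | 15.0 | 45.4 |
| midnight | 8.00 | 14.8 | 46.4 |
| midnight | 10.0 | 15.2 | 44.9 |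
| spring | 1.25 | 13.5 | 40.3 |
| spring | 3.00 | 12.4 | 39.5 |
| spring | 6.00 | 14.0 | 40.7 |
| spring | 10.0 | 13.4 | 40.9 |

(standard deviation of a reading: 0.5 percentage points)

- the reaction counts as stopped when no species that holds the substrate changes by six tenths of a point or more over the second half of the time

- the state of affairs at 8.0 d: stopped, and by what, or still going (all of the substrate has reacted / forward and back rates have come level / the reagent has run out first / it is still moving)
- how much single product there is at 8.0 d, in percent of the substrate charged
- how much isomer of the product there is at 8.0 d, in percent of the substrate charged
- how much double product there is at 8.0 d, in percent of the substrate charged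

Time looked like the wrong lever, since the isomer in the spring run moved by 0.6 percentage points between 1.25 d and 10.0 d, against a scatter of 0.5 points. Between first and last reading the single product fell by 0.8 points in the midnight run and 0.1 points in the spring run, which I did not expect if reagent were still at work carrying it on to double product. So I looked at the reagent share ε, the percent of substrate charged found as single product plus isomer, divided by the equivalents of reagent charged. It read 20.3% in the midnight run and fell to 17.9% in the more concentrated spring run.

Interpolated linearly in substrate concentration, ε came to 19.4% for the flask, the part of its reagent I expected to find as single product plus isomer, which means 58.1% of the substrate in those two species. Even if the remaining substrate had become double product, the products would hold 47.3% of the reagent, so I suspected a loss of reagent outside these species, and I ran the recipe unchanged to test ε.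

The forecast said forward and back rates have come level, “inferred rather than proven”, with 14.4% single product, 43.4% isomer and 13% double product. There I parted from it, for my suspicion lay on the reagent.

    substrate + reagent → single product (k = 0.0984 M⁻¹ min⁻¹)
    reagent + single product → double product (k = 0.0247 M⁻¹ min⁻¹)
    single product ⇌ isomer of the product (K = 3.10, k = 0.0252 min⁻¹)
    2 reagent → self-condensation product (k = 0.0919 M⁻¹ min⁻¹)

The state of the flask at 8.0 d was this: the reagent has run out first, with 0% of its charge left, and the flask held 13.9% single product, 43.1% isomer and 3.89% double product. By 4.00 d the reagent, the limiting reagent here, stood at 0% of its charge, with 0.118 M self-condensation product and 39.1% substrate unreacted. The reagent share of this flask came to 19.0%, and a flask with 0.040 M substrate at the same equivalents reached a higher share of 21.3%.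

The numbers in the tables were generated by integration for an exercise, and the scatter is random.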